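**Plan**

- Retrosynthetic cuts, in order: the two C4=C15 bonds (ketone methylenation); the four cyclopropane bonds C1–C2/C2–C3 and C1′–C2′/C2′–C3′ (methylene transfer to a dimeric bis-cyclopentenol); the cyclobutane bonds C8–C8′ and C9–C9′ ([2+2] of a monomeric dienol lactone); the butenolide bonds C7–C11 and O–C12 (pyruvate aldol); C1=C3 of ring A (aldol condensation); ring B goes back to (1R,5R)-(+)-verbenone.
- Forward order of rings: ring B (opening of the cyclobutane of the verbenone–vinyl adduct), ring A (cyclopentenone, then the 4β-ol), butenolide, cyclobutane by photodimerisation, both cyclopropanes, both exocyclic methylenes.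
- Enabling feature: in each half the cyclopropane methylene C2 lies on the β-face of the five-membered ring A (C1–C3–C4–C5–C10), syn to the C14 methyl on C10, and C3 is bonded to C4, the carbon that ends as C4=C15. A temporary 4β-hydroxyl there can steer a zinc carbenoid onto that hindered face of C1=C3.
- Stereochemistry: C5 is verbenone's own stereocentre; C10 follows from cuprate attack anti to the gem-dimethyl bridge; the C4 carbinol from α-face hydride delivery; C8/C9/C8′/C9′ from head-to-head, α-face photodimerisation of a single enantiomer; C1/C3/C1′/C3′ from hydroxyl direction.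

Key step: step 14

Remark: lindenane numbering (C1–C15) is used for all intermediates and β means the face of the C10 methyl (C14); the Lewis-acid opening of ketone 3 is assumed to end by proton loss to the isopropenyl group, and (1R,5R)-(+)-verbenone is taken as a commercial chiral-pool material.

**Route**

Step 1
Reactants: 1 (1R,5R)-(+)-verbenone; 2 vinylmagnesium bromide
Product: 3 (1R,4S,5S)-4-ethenyl-4,6,6-trimethylbicyclo[3.1.1]heptan-2-one
Conditions: CH2=CHMgBr, CuI (10 mol %), THF, −40 → 0 °C; then H2O/NH4Cl
Reagents that add atoms: vinylmagnesium bromide (C=C[Mg]Br)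
Why: Copper-catalysed 1,4-addition of a vinyl Grignard reagent to verbenone is a known conjugate addition, and the cuprate attacks C4 from the CH2-bridge side, anti to the gem-dimethyl bridge, so the quaternary centre (later C10) is set with vinyl trans to the bridge carbon that becomes the C5 substituent.

Step 2
Reactants: 3 vinyl ketone; 4 acetic anhydride
Product: 5 (4S,5S)-5-ethenyl-5-methyl-4-(prop-1-en-2-yl)cyclohex-1-en-1-yl acetate
Conditions: Zn(OAc)2, BF3·OEt2, Ac2O, 0 °C → rt
Reagents that add atoms: acetic anhydride (CC(=O)OC(C)=O)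
Why: Lewis-acid-mediated fragmentation of the α-cyclobutyl ketone (C1–C6 cleavage to a tertiary cation that loses a proton, with the enolate caught as its acetate) is the established way to open pinane ketones to cyclohexenyl acetates, and since neither stereocentre takes part the trans vinyl/isopropenyl relationship (later C10/C5) is carried over.

Step 3
Reactants: 5 enol acetate
Product: 6 (3S,4S)-3-ethenyl-3-methyl-4-(prop-1-en-2-yl)cyclohexan-1-one
Conditions: K2CO3 (cat.), MeOH, rt
Reagents that add atoms: none
Why: Base-catalysed transesterification of the enol acetate with methanol releases the C8 ketone under conditions that cannot epimerise C5 (not α to the carbonyl) or the quaternary C10.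

Step 4
Reactants: 6 ketone; 7 ethylene glycol
Product: 8 (7S,8S)-7-ethenyl-7-methyl-8-(prop-1-en-2-yl)-1,4-dioxaspiro[4.5]decane
Conditions: HOCH2CH2OH, PPTS (cat.), benzene, reflux, Dean–Stark
Reagents that add atoms: ethylene glycol (OCCO)
Why: Acid-catalysed ketalisation with azeotropic water removal masks the C8 ketone as a dioxolane that survives ozone, hydroxide and borohydride, and PPTS is mild enough to leave the 1,1-disubstituted alkene in place.

Step 5
Reactants: 8 dioxolane diene; 9 ozone
Product: 11 (7R,8R)-8-acetyl-7-methyl-1,4-dioxaspiro[4.5]decane-7-carbaldehyde, via bis-ozonide 10 (not isolated)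
Conditions: O3, CH2Cl2, −78 °C; then Me2S, −78 °C → rt
Reagents that add atoms: ozone ([O-][O+]=O)
Why: Ozonolysis with reductive work-up cleaves both terminal alkenes at once, turning the vinyl group into a non-enolisable aldehyde on the quaternary carbon (C1) and the isopropenyl group into the methyl ketone (C4 with C3), a 1,4-dicarbonyl pair set up for cyclopentenone formation.

Step 6
Reactants: 11 keto aldehyde
Product: 13 (3aS,7aR)-5,5-(ethylenedioxy)-3a-methyl-3a,4,5,6,7,7a-hexahydro-1H-inden-1-one (trans-fused; lindenane C4 ketone with C1=C3), via β-hydroxy ketone 12 (not isolated)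
Conditions: KOH (cat.), MeOH, 0 °C → rt, short reaction time
Reagents that add atoms: none
Why: Intramolecular aldol condensation of a 4-oxo aldehyde to a cyclopent-2-enone, in which only the acetyl methyl (C3) can attack the α-hydrogen-free aldehyde (C1) in a five-membered sense, while the hindered C5–H between the carbonyl and the quaternary centre should not exchange under brief, cold, dilute hydroxide, so the trans ring fusion of 11 is retained.

Step 7
Reactants: 13 enone
Product: 14 (1S,3aS,7aR)-5,5-(ethylenedioxy)-3a-methyl-3a,4,5,6,7,7a-hexahydro-1H-inden-1-ol (lindenane 4β-OH, cis to the angular methyl)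
Conditions: NaBH4, CeCl3·7H2O, MeOH, −78 °C
Reagents that add atoms: none
Why: Luche 1,2-reduction of the enone, in which hydride adds to C4 from the α-face, anti to the axial C10 methyl and past the small 5α-H, should give the 4β-alcohol (4S) needed to direct the later methylene transfer.

Step 8
Reactants: 14 allylic alcohol; 15 tert-butyl(chloro)diphenylsilane
Product: 16 4β-(tert-butyldiphenylsilyloxy) dioxolane (TBDPS ether of 14)
Conditions: TBDPSCl, imidazole, DMF, rt
Reagents that add atoms: tert-butyl(chloro)diphenylsilane (CC(C)(C)[Si](Cl)(c1ccccc1)c1ccccc1)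
Why: Standard silylation of a secondary alcohol, the TBDPS ether being chosen because it tolerates aqueous acid, LDA and hot TsOH and leaves with fluoride.

Step 9
Reactants: 16 silyl ether ketal; 17 water
Product: 18 4β-(tert-butyldiphenylsilyloxy) C8 ketone (trans-fused 3a-methyl-hexahydroinden-5-one with C1=C3)
Conditions: 1 M HCl, THF, rt
Reagents that add atoms: water (O)
Why: Acid-catalysed acetal hydrolysis frees the C8 ketone, and the TBDPS ether and the isolated ring-A alkene are stable to dilute HCl at room temperature.

Step 10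
Reactants: 18 ketone; 19 ethyl pyruvate
Product: 21 ethyl 2-hydroxy-2-(C7-yl)propanoate aldol adduct of 18 (mixture at C7 and C11), via lithium enolate 20 (not isolated)
Conditions: LDA, THF, −78 °C; then ethyl pyruvate, −78 °C; then AcOH
Reagents that add atoms: ethyl pyruvate (CCOC(=O)C(C)=O)
Why: Directed aldol addition in which LDA removes the kinetic C7 proton (C9 is neopentylic, next to the quaternary C10) and the lithium enolate adds to the ketone carbonyl of ethyl pyruvate; the two new centres (C7, C11) become sp2 in the next step, so their mixture is of no consequence.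

Step 11
Reactants: 21 aldol adduct
Product: 22 monomeric dienol lactone (4β-OTBDPS; C1=C3, C7=C11, C8=C9; 12,8-olide; 5α-H, 10β-CH3)
Conditions: p-TsOH·H2O (cat.), benzene, reflux, Dean–Stark
Reagents that add atoms: none
Why: Acid-catalysed lactonisation with double dehydration (loss of ethanol and water), the usual way to turn pyruvate aldols of ring-B ketones into α-methyl-γ-alkylidene butenolides, should give the fully conjugated C7=C11/C8=C9 dienol lactone as the thermodynamic product.

Step 12
Reactants: 22 dienol lactone (two molecules)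
Product: 23 head-to-head anti cyclobutane dimer, 4β,4′β-bis(TBDPS ether)
Conditions: hν (medium-pressure Hg lamp, Pyrex, λ > 300 nm), degassed hexane/CH2Cl2, ca. 0.1 M, rt
Reagents that add atoms: none
Why: [2+2] Photodimerisation of a γ-alkylidene butenolide at its enol C8=C9 bond, the reaction type by which dienol lactones of this family dimerise head to head, in which each molecule reacts on the α-face of ring B, anti to the axial C10 methyl, and the halves join anti across the new cyclobutane, fixing C8, C9, C8′ and C9′; because the monomer is a single enantiomer only the C2-symmetric homodimer can form.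

Step 13
Reactants: 23 bis(silyl ether) dimer
Product: 24 dimeric bis-cyclopentenol (4β,4′β-diol; cyclobutane-linked bis-butenolide with C1=C3 and C1′=C3′)
Conditions: HF·pyridine, pyridine, THF, 0 °C → rt
Reagents that add atoms: none
Why: Fluoride-mediated cleavage of the silyl ethers under buffered, non-basic conditions that leave the butenolides and the allylic alcohols untouched.

Step 14
Reactants: 24 dimeric diol; 25 diiodomethane; 26 diethylzinc
Product: 28 bis(cyclopropyl carbinol) (4β,4′β-diol with both 1,3-cyclopropanes on the β-face), via bis(ethylzinc alkoxide) 27 (not isolated)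
Conditions: Et2Zn (6 equiv), CH2I2 (12 equiv), CH2Cl2, 0 °C → rt; then aq. NH4Cl
Reagents that add atoms: diiodomethane (ICI)
Why: Diethylzinc first converts both 4β-hydroxyls into ethylzinc alkoxides, and the iodomethylzinc carbenoid formed from Et2Zn and CH2I2 is held by each alkoxide and hands its methylene to the neighbouring C1=C3 bond through the butterfly transition state of the Furukawa-modified, hydroxyl-directed Simmons–Smith reaction, the closest known reaction type being cyclopropanation of cyclopent-2-en-1-ols. Each cyclopropane (C1–C2–C3 and C1′–C2′–C3′) closes by a concerted [2+1] methylene transfer in which C1–C2 and C2–C3 form together, so the cis fusion of each bicyclo[3.1.0]hexane is automatic. The four new stereocentres C1, C3, C1′ and C3′ are all set by the C4/C4′ carbinol configuration, since delivery is syn to oxygen, that is, to the β-face that also carries the C10 methyl. The step needs facial selectivity against the steric bias of the quaternary C10, which would send an undirected reagent to the α-face, and coordination to the zinc alkoxide on the carbon next to C3 secures it. It also needs chemoselectivity, which the substrate provides because the tetrasubstituted, ester-conjugated C7=C11 bonds are too electron-poor and hindered for the electrophilic carbenoid. Excess reagent should drive both ends to completion so that no mono-cyclopropane remains.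

Step 15
Reactants: 28 bis(cyclopropyl carbinol)
Product: 29 bis(cyclopropyl ketone) (C4 and C4′ ketones)
Conditions: Dess–Martin periodinane, NaHCO3, CH2Cl2, 0 °C → rt
Reagents that add atoms: none
Why: Dess–Martin oxidation of secondary cyclopropyl carbinols is fast and neutral when buffered, so the trans ring fusion at C5/C5′ (now α to a ketone) should not epimerise and the cyclopropanes are not opened.

Step 16
Reactants: 29 diketone; 30 dibromomethane
Product: 31 target dimer CNP0265879.1
Conditions: Zn, CH2Br2, TiCl4 (reagent pre-formed in THF, 0 °C), CH2Cl2, 0 °C → rt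
Reagents that add atoms: dibromomethane (BrCBr)
Why: Lombardo methylenation, whose non-basic CH2Br2/Zn/TiCl4 reagent converts hindered, epimerisable ketones into methylene groups without enolisation and does not touch lactone carbonyls, should form C4=C15 and C4′=C15′ with C5/C5′ intact.

**Compound list**

1 | (1R,5R)-(+)-verbenone | CC1=CC(=O)[C@@H]2C[C@H]1C2(C)C | starting material
2 | vinylmagnesium bromide | C=C[Mg]Br | starting material
3 | (1R,4S,5S)-4-ethenyl-4,6,6-trimethylbicyclo[3.1.1]heptan-2-one | C=C[C@]1(C)CC(=O)[C@@H]2C[C@H]1C2(C)C | intermediate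
4 | acetic anhydride | CC(=O)OC(C)=O | starting material
5 | (4S,5S)-5-ethenyl-5-methyl-4-(prop-1-en-2-yl)cyclohex-1-en-1-yl acetate | C=C[C@]1(C)CC(OC(C)=O)=CC[C@H]1C(C)=C | intermediate
6 | (3S,4S)-3-ethenyl-3-methyl-4-(prop-1-en-2-yl)cyclohexan-1-one | C=C[C@]1(C)CC(=O)CC[C@H]1C(C)=C | intermediate
7 | ethylene glycol | OCCO | starting material
8 | (7S,8S)-7-ethenyl-7-methyl-8-(prop-1-en-2-yl)-1,4-dioxaspiro[4.5]decane | C=C[C@]1(C)CC2(OCCO2)CC[C@H]1C(C)=C | intermediate
9 | ozone | [O-][O+]=O | starting material
10 | bis-ozonide | C[C@@]1(C2OCOO2)CC2(OCCO2)CC[C@H]1C1(C)OCOO1 | intermediate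
11 | (7R,8R)-8-acetyl-7-methyl-1,4-dioxaspiro[4.5]decane-7-carbaldehyde | O=C[C@]1(C)CC2(OCCO2)CC[C@H]1C(C)=O | intermediate
12 | β-hydroxy ketone | O=C1CC(O)[C@@]2(C)[C@H]1CCC1(OCCO1)C2 | intermediate
13 | (3aS,7aR)-5,5-(ethylenedioxy)-3a-methyl-3a,4,5,6,7,7a-hexahydro-1H-inden-1-one | O=C1C=C[C@@]2(C)[C@H]1CCC1(OCCO1)C2 | intermediate
14 | (1S,3aS,7aR)-5,5-(ethylenedioxy)-3a-methyl-3a,4,5,6,7,7a-hexahydro-1H-inden-1-ol | O[C@H]1C=C[C@@]2(C)[C@H]1CCC1(OCCO1)C2 | intermediate
15 | tert-butyl(chloro)diphenylsilane | CC(C)(C)[Si](Cl)(c1ccccc1)c1ccccc1 | starting material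
16 | TBDPS ether of 14 | CC(C)(C)[Si](c1ccccc1)(c1ccccc1)O[C@H]1C=C[C@@]2(C)[C@H]1CCC1(OCCO1)C2 | intermediate
17 | water | O | starting material
18 | 4β-silyloxy C8 ketone | CC(C)(C)[Si](c1ccccc1)(c1ccccc1)O[C@H]1C=C[C@@]2(C)[C@H]1CCC(=O)C2 | intermediate
19 | ethyl pyruvate | CCOC(=O)C(C)=O | starting material
20 | lithium enolate | CC(C)(C)[Si](c1ccccc1)(c1ccccc1)O[C@H]1C=C[C@@]2(C)[C@H]1CC=C(O[Li])C2 | intermediate
21 | pyruvate aldol adduct (C7, C11 epimers) | CC(C)(C)[Si](c1ccccc1)(c1ccccc1)O[C@H]1C=C[C@@]2(C)[C@H]1CC(C(C)(O)C(=O)OCC)C(=O)C2 | intermediate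
22 | monomeric dienol lactone, 4β-OTBDPS | CC(C)(C)[Si](c1ccccc1)(c1ccccc1)O[C@H]1C=C[C@@]2(C)[C@H]1CC1=C(C)C(=O)OC1=C2 | intermediate
23 | head-to-head anti photodimer, bis(TBDPS ether) | CC(C)(C)[Si](c1ccccc1)(c1ccccc1)O[C@H]1C=C[C@@]2(C)[C@H]1CC1=C(C)C(=O)O[C@]13[C@H]2[C@H]1[C@@]2(C)C=C[C@H](O[Si](c4ccccc4)(c4ccccc4)C(C)(C)C)[C@@H]2CC2=C(C)C(=O)O[C@@]213 | intermediate
24 | dimeric bis-cyclopentenol (4β,4′β-diol) | O[C@H]1C=C[C@@]2(C)[C@H]1CC1=C(C)C(=O)O[C@]13[C@H]2[C@H]1[C@@]2(C)C=C[C@H](O)[C@@H]2CC2=C(C)C(=O)O[C@@]213 | intermediate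
25 | diiodomethane | ICI | starting material
26 | diethylzinc | CC[Zn]CC | starting material
27 | bis(ethylzinc alkoxide) | CC[Zn]O[C@H]1C=C[C@@]2(C)[C@H]1CC1=C(C)C(=O)O[C@]13[C@H]2[C@H]1[C@@]2(C)C=C[C@H](O[Zn]CC)[C@@H]2CC2=C(C)C(=O)O[C@@]213 | intermediate
28 | bis(cyclopropyl carbinol) | O[C@H]1[C@H]2C[C@H]2[C@@]2(C)[C@H]1CC1=C(C)C(=O)O[C@]13[C@H]2[C@H]1[C@@]2(C)[C@@H]4C[C@@H]4[C@H](O)[C@@H]2CC2=C(C)C(=O)O[C@@]213 | intermediate
29 | bis(cyclopropyl ketone) | O=C1[C@H]2C[C@H]2[C@@]2(C)[C@H]1CC1=C(C)C(=O)O[C@]13[C@H]2[C@H]1[C@@]2(C)[C@@H]4C[C@@H]4C(=O)[C@@H]2CC2=C(C)C(=O)O[C@@]213 | intermediate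
30 | dibromomethane | BrCBr | starting material
31 | CNP0265879.1 | C=C1[C@H]2C[C@H]2[C@@]2(C)[C@H]1CC1=C(C)C(=O)O[C@]13[C@H]2[C@H]1[C@@]2(C)[C@@H]4C[C@@H]4C(=C)[C@@H]2CC2=C(C)C(=O)O[C@@]213 | target

**Totals**

Total step count: 16. Longest linear sequence: 16 steps from (+)-verbenone (the route is linear; step 12 joins two molecules of the same monomer).

**Steps most likely to fail**

1. Step 12. The excited dienol lactone may be consumed within one molecule before it meets a second one, because C8=C9 and the ring-A C1=C3 bond are a 1,4-diene across C10 and could rearrange in the di-π-methane manner; addition to the wrong alkene or face is also possible. The fallback removes the ring-A double bond before the photochemical step and restores it on the dimer. It sets out from silyl ether 16. Hydrogenation (H2, PtO2, EtOAc) would give the saturated silyl ether ketal F1, and aqueous HCl in THF the saturated ketone F2. LDA and ethyl pyruvate would give the aldol adduct F3, and TsOH in refluxing benzene the saturated dienol lactone F4, which carries no second alkene. Irradiation as in step 12 would give the saturated bis(silyl ether) dimer F5, HF·pyridine the saturated diol F6, and buffered Dess–Martin periodinane the bis-cyclopentanone F7. Kinetic enolisation toward the C3/C3′ methylenes (LDA, TMSCl, −78 °C) would give the bis(silyl enol ether) F8, and Saegusa–Ito oxidation (Pd(OAc)2, MeCN) the bis-enone F9. Luche reduction with α-face hydride delivery, as in step 7, then comes back to the route at diol 24.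

2. Step 6. Base may exchange the C5–H next to the acetyl group, or in the enone once formed, and so erode the trans ring fusion toward the more stable cis-fused hydrindenone; the aldol may also stop before dehydration. The fallback closes ring A by ring-closing metathesis under neutral conditions and sets out from diene 8. Lemieux–Johnson cleavage (OsO4 cat., NaIO4, 2,6-lutidine, dioxane/H2O) should attack the unhindered 1,1-disubstituted isopropenyl group in preference to the neopentylic vinyl group and give the methyl ketone F10. Kinetic enolisation (LDA, −78 °C) and Eschenmoser's salt would give the Mannich base F11, and N-methylation and elimination (MeI; NaHCO3) the vinyl ketone F12. Ring-closing metathesis (Grubbs second-generation catalyst, CH2Cl2, 40 °C) then forms C1=C3 and comes back to the route at enone 13.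

3. Step 16. The two ketones, each flanked by a cyclopropane and a ring-fusion methine, may react sluggishly with the titanium–zinc reagent, which would allow epimerisation at C5/C5′ or leave one ketone unreacted. The fallback is a two-stage Peterson olefination and sets out from diketone 29. (Trimethylsilyl)methyllithium pre-mixed with anhydrous CeCl3 (THF, −78 °C), a weakly basic nucleophile suited to hindered, enolisable ketones and slow toward lactones at that temperature, would give the bis(β-hydroxysilane) F13. Syn-elimination with KH (THF, 0 °C) would then install both exocyclic methylenes and come back to the route at target 31.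

**Further compounds**

F1 | step 12 | saturated silyl ether ketal | CC(C)(C)[Si](c1ccccc1)(c1ccccc1)O[C@H]1CC[C@@]2(C)[C@H]1CCC1(OCCO1)C2
F2 | step 12 | saturated silyl ether ketone | CC(C)(C)[Si](c1ccccc1)(c1ccccc1)O[C@H]1CC[C@@]2(C)[C@H]1CCC(=O)C2
F3 | step 12 | pyruvate aldol adduct of F2 | CC(C)(C)[Si](c1ccccc1)(c1ccccc1)O[C@H]1CC[C@@]2(C)[C@H]1CC(C(C)(O)C(=O)OCC)C(=O)C2
F4 | step 12 | saturated dienol lactone | CC(C)(C)[Si](c1ccccc1)(c1ccccc1)O[C@H]1CC[C@@]2(C)[C@H]1CC1=C(C)C(=O)OC1=C2
F5 | step 12 | saturated bis(silyl ether) dimer | CC(C)(C)[Si](c1ccccc1)(c1ccccc1)O[C@H]1CC[C@@]2(C)[C@H]1CC1=C(C)C(=O)O[C@]13[C@H]2[C@H]1[C@@]2(C)CC[C@H](O[Si](c4ccccc4)(c4ccccc4)C(C)(C)C)[C@@H]2CC2=C(C)C(=O)O[C@@]213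
F6 | step 12 | saturated dimer diol | O[C@H]1CC[C@@]2(C)[C@H]1CC1=C(C)C(=O)O[C@]13[C@H]2[C@H]1[C@@]2(C)CC[C@H](O)[C@@H]2CC2=C(C)C(=O)O[C@@]213
F7 | step 12 | bis-cyclopentanone dimer | O=C1CC[C@@]2(C)[C@H]1CC1=C(C)C(=O)O[C@]13[C@H]2[C@H]1[C@@]2(C)CCC(=O)[C@@H]2CC2=C(C)C(=O)O[C@@]213
F8 | step 12 | bis(trimethylsilyl enol ether) | C[Si](C)(C)OC1=CC[C@@]2(C)[C@H]1CC1=C(C)C(=O)O[C@]13[C@H]2[C@H]1[C@@]2(C)CC=C(O[Si](C)(C)C)[C@@H]2CC2=C(C)C(=O)O[C@@]213
F9 | step 12 | bis-enone dimer | O=C1C=C[C@@]2(C)[C@H]1CC1=C(C)C(=O)O[C@]13[C@H]2[C@H]1[C@@]2(C)C=CC(=O)[C@@H]2CC2=C(C)C(=O)O[C@@]213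
F10 | step 6 | 1-[(7S,8R)-7-ethenyl-7-methyl-1,4-dioxaspiro[4.5]decan-8-yl]ethan-1-one | C=C[C@]1(C)CC2(OCCO2)CC[C@H]1C(C)=O
F11 | step 6 | Mannich base (3-dimethylaminopropanoyl analogue of F10) | C=C[C@]1(C)CC2(OCCO2)CC[C@H]1C(=O)CCN(C)C
F12 | step 6 | vinyl ketone (propenoyl analogue of F10) | C=C[C@]1(C)CC2(OCCO2)CC[C@H]1C(=O)C=C
F13 | step 16 | bis(β-hydroxysilane) (C4/C4′ carbinol epimers) | C[Si](C)(C)CC1(O)[C@H]2C[C@H]2[C@@]2(C)[C@H]1CC1=C(C)C(=O)O[C@]13[C@H]2[C@H]1[C@@]2(C)[C@@H]4C[C@@H]4C(O)(C[Si](C)(C)C)[C@@H]2CC2=C(C)C(=O)O[C@@]213
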